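The catalyst is what I follow in this flask.

    partner + protic impurity → quenched reagent (k1 = 9.9 M⁻¹ min⁻¹)
    catalyst intermediate B → free catalyst + product (k2 = 0.11 min⁻¹)
    substrate + free catalyst → catalyst intermediate A (k3 = 9.8 M⁻¹ min⁻¹)
    solid reagent ⇌ partner, rate k4*(cs4 - [partner]) while solid is left; crystals form when [partner] > cs4 (cs4 = 37 mM, k4 = 0.0016 min⁻¹)
    partner + catalyst intermediate A ⇌ catalyst intermediate B (K5 = 7.9 M⁻¹, k5 = 5.4 M⁻¹ min⁻¹)

substrate 0.35 M; solid reagent 1.10 equiv; protic impurity 7.00 mM; free catalyst 2.5 mol%

- as a solid, counted per litre of solution: solid reagent
- at the start none of the solid reagent is in solution
- charge of substrate (flask): 0.35 M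

- the form that holds most of the catalyst when 10% of the substrate are converted (catalyst intermediate B / catalyst intermediate A / free catalyst)
- its share of the catalyst then

The flask is charged with 1.10 equiv of solid reagent, more than the substrate, yet I expect the catalyst to sit in intermediate A, which waits for partner. But the catalyst meets dissolved partner, not the charge.

I follow one catalyst. Free, it is captured by substrate at 210 h⁻¹, faster than intermediate B releases it at 6.6 h⁻¹, so I count just A and B. From B it goes back at 0.684 min⁻¹ or on to product at 0.11 min⁻¹, so 13.9% of its visits end in product. It leaves A in proportion to dissolved partner. Equal flows both ways make B over A equal to dissolved partner over 42.0% of the substrate charge. I call this the half-way level: the dissolved partner at which A and B hold equal shares.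

Saturation is 10.6% of the charge, a quarter of that level, and even there A holds 79.8%. I set the dissolution feed equal to the catalyst's turnover and get 2.08% of the charge, lower than saturation, so A holds 95.3%. This balance leaves out the protic impurity. Its charge takes 1.97 h of full feed and the balance settles with a half-time of 1.42 h. Beyond the 2.5 mol% of substrate held on the catalyst, the rest of the 10% conversion takes 9.20 h at that level, longer than those two together.

The forecast names catalyst intermediate A at 95%: “intermediate A is the clear resting state”.

The simulation gives catalyst intermediate A at 95.0%, with intermediate B at 4.85% and free catalyst at 0.173%.

By 3.00 h in this flask the protic impurity is down to 10.7% of its charge, half of its reaction with partner up to then being done by 1.34 h, while dissolved partner stands at 0.701% of the substrate charge and product at 0.413%. By 30.0 h the impurity stands at 0%, product at 20.8% and dissolved partner at 2.16%; over the half-way level that puts intermediate B at 4.90%, and the flask holds 4.89%.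

The constants come from no measurement.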